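**Retrosynthetic overview**
- The target comes from a bicyclic hydroxy lactone by acylation of the ring hydroxyl and unmasking of the α-methylene lactone (sulfide oxidation, syn-elimination).
- The cyclohexene ring is formed last, by ring-closing metathesis that makes the tetrasubstituted C=C.
- The metathesis diene comes from a Nozaki–Hiyama–Kishi union of fragment A (side-chain vinyl triflate already carrying its isobutyrate) with fragment B (γ-lactone aldehyde).
- Fragment A: copper-catalysed asymmetric allylic methylation sets the side-chain stereocentre, then Wacker oxidation and triflation. Fragment B: chromium-catalysed asymmetric allylation/lactonisation of a Baylis–Hillman bromide with 3-methylbut-3-enal sets both lactone stereocentres.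
- Ring order: γ-lactone first (fragment B), cyclohexene last.

Assumption: the ligand antipodes in steps 3 and 9 are those that give the configurations drawn, and sulfide 19 is drawn as its favoured 3,4-trans epimer (the 3-epimer reacts identically and converges at step 15).

**Route**

Step 1
Reactants: 1 pent-4-en-1-ol; 2 2-methylpropanoyl chloride
Product: 3 pent-4-en-1-yl 2-methylpropanoate
Conditions: Et3N, DMAP (cat.), CH2Cl2, 0 °C → rt
Reagents that add atoms: none
Why: DMAP-catalysed O-acylation (nucleophilic acyl substitution) of the primary alcohol installs the first isobutyrate, which is inert to every later step on this branch.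

Step 2
Reactants: 3 pent-4-en-1-yl 2-methylpropanoate; 4 (2E)-1,4-dibromobut-2-ene
Product: 5 (4E)-6-bromohex-4-en-1-yl 2-methylpropanoate
Conditions: second-generation Grubbs catalyst (3 mol %), 4 (3 equiv), CH2Cl2, 40 °C
Reagents that add atoms: none
Why: Olefin cross-metathesis of the terminal alkene with excess symmetrical dibromobutene gives the E-allylic bromide under thermodynamic control, with no stereocentre formed.

Step 3
Reactants: 5 (4E)-6-bromohex-4-en-1-yl 2-methylpropanoate
Product: 6 (4S)-4-methylhex-5-en-1-yl 2-methylpropanoate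
Conditions: MeMgBr (1.2 equiv), CuBr·SMe2 (2 mol %), Taniaphos (2.4 mol %), CH2Cl2, −78 °C
Reagents that add atoms: methylmagnesium bromide, C[Mg]Br
Why: Copper-catalysed asymmetric allylic alkylation (anti SN2′ attack of the chiral methylcopper species at the γ-carbon) gives the branched alkene and sets the methyl-bearing stereocentre as S under ligand control, the ester being untouched by the Grignard reagent at −78 °C.

Step 4
Reactants: 6 (4S)-4-methylhex-5-en-1-yl 2-methylpropanoate
Product: 7 (4S)-4-methyl-5-oxohexyl 2-methylpropanoate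
Conditions: PdCl2 (10 mol %), CuCl (20 mol %), O2 (1 atm), DMF/H2O (7:1), rt
Reagents that add atoms: water, O
Why: Tsuji–Wacker oxidation hydrates the terminal alkene with Markovnikov selectivity to the methyl ketone (O2 as terminal oxidant) under near-neutral conditions that do not enolise the adjacent stereocentre.

Step 5
Reactants: 7 (4S)-4-methyl-5-oxohexyl 2-methylpropanoate
Product: 9 (4S)-4-methyl-5-[(trifluoromethanesulfonyl)oxy]hex-5-en-1-yl 2-methylpropanoate, via potassium enolate 8 (not isolated)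
Conditions: KN(SiMe3)2 (1.05 equiv), THF, −78 °C (ketone added to base); then PhNTf2, −78 → 0 °C
Reagents that add atoms: N-phenylbis(trifluoromethanesulfonimide), O=S(=O)(N(c1ccccc1)S(=O)(=O)C(F)(F)F)C(F)(F)F
Why: Kinetic deprotonation at the unhindered methyl group followed by O-sulfonylation (enol triflate formation) gives the 2-triflyloxy-1-alkene without touching the α-stereocentre or the less acidic ester.

Step 6
Reactants: 10 methyl prop-2-enoate; 11 2,2-dimethoxyacetaldehyde
Product: 12 methyl 3-hydroxy-4,4-dimethoxy-2-methylidenebutanoate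
Conditions: DABCO (0.5 equiv), 1,4-dioxane/H2O (1:1), rt, 48 h
Reagents that add atoms: none
Why: Morita–Baylis–Hillman reaction of the acrylate with the activated non-enolisable aldehyde gives the allylic alcohol, whose stereocentre is irrelevant because it is erased in the next step.

Step 7
Reactants: 12 methyl 3-hydroxy-4,4-dimethoxy-2-methylidenebutanoate
Product: 13 methyl (2Z)-2-(bromomethyl)-4,4-dimethoxybut-2-enoate
Conditions: NBS, Me2S, CH2Cl2, 0 °C → rt
Reagents that add atoms: N-bromosuccinimide, O=C1CCC(=O)N1Br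
Why: Activation of the alcohol as an alkoxysulfonium salt and SN2′ attack of bromide (allylic transposition) gives the conjugated primary bromide with the acetal-bearing carbon cis to CH2Br, under acid-free conditions so the acetal survives.

Step 8
Reactants: 14 3-methylbut-3-en-1-ol
Product: 15 3-methylbut-3-enal
Conditions: Dess–Martin periodinane, NaHCO3, CH2Cl2, 0 °C; cold filtered solution used at once
Reagents that add atoms: none
Why: Dess–Martin oxidation under bicarbonate buffering gives the β,γ-unsaturated aldehyde without conjugation to the enal, provided it is used immediately.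

Step 9
Reactants: 13 methyl (2Z)-2-(bromomethyl)-4,4-dimethoxybut-2-enoate; 15 3-methylbut-3-enal
Product: 18 (4R,5R)-4-(dimethoxymethyl)-3-methylidene-5-(2-methylprop-2-en-1-yl)oxolan-2-one, via silyl ether 16 (not isolated), via hydroxy ester 17 (not isolated)
Conditions: CrCl2 (10 mol %), chiral 1,8-bis(4-isopropyloxazolin-2-yl)carbazole ligand (12 mol %), Mn (2 equiv), Me3SiCl (1.5 equiv), iPr2NEt (30 mol %), THF, 0 °C → rt; then PPTS, MeOH, 40 °C
Reagents that add atoms: none
Why: Catalytic asymmetric Nozaki–Hiyama allylation (Barbier-type, Mn as terminal reductant, Me3SiCl for turnover) through a closed chair transition state of the allylchromium reagent whose acetal substituent is cis to CH2Cr gives the syn adduct with the carbinol face chosen by the ligand, so that acid-catalysed lactonisation delivers the cis-4,5-disubstituted (4R,5R) α-methylene lactone.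

Step 10
Reactants: 18 (4R,5R)-4-(dimethoxymethyl)-3-methylidene-5-(2-methylprop-2-en-1-yl)oxolan-2-one
Product: 19 (3R,4R,5R)-4-(dimethoxymethyl)-5-(2-methylprop-2-en-1-yl)-3-[(phenylsulfanyl)methyl]oxolan-2-one
Conditions: PhSH (1.1 equiv), Et3N (0.2 equiv), CH2Cl2, 0 °C → rt
Reagents that add atoms: thiophenol, Sc1ccccc1
Why: Base-catalysed thia-Michael addition masks the exocyclic enoate so that the neighbouring ring carbon no longer carries an allylic hydrogen, the new C-3 centre settling trans to C-4 under the reversible conditions and being destroyed again in step 15.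

Step 11
Reactants: 19 (3R,4R,5R)-4-(dimethoxymethyl)-5-(2-methylprop-2-en-1-yl)-3-[(phenylsulfanyl)methyl]oxolan-2-one
Product: 20 (2R,3R,4R)-2-(2-methylprop-2-en-1-yl)-5-oxo-4-[(phenylsulfanyl)methyl]oxolane-3-carbaldehyde
Conditions: 1 M aq HCl/THF (1:2), 0 °C → rt; used crude
Reagents that add atoms: water, O
Why: Acid-catalysed acetal hydrolysis in a water-rich medium (hydration of the oxocarbenium ion outruns Prins closure onto the methallyl group) liberates the aldehyde without touching the existing stereocentres.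

Step 12
Reactants: 9 (4S)-4-methyl-5-[(trifluoromethanesulfonyl)oxy]hex-5-en-1-yl 2-methylpropanoate; 20 (2R,3R,4R)-2-(2-methylprop-2-en-1-yl)-5-oxo-4-[(phenylsulfanyl)methyl]oxolane-3-carbaldehyde
Product: 21 (4S,6S)-6-hydroxy-4-methyl-5-methylidene-6-[(2R,3S,4R)-2-(2-methylprop-2-en-1-yl)-5-oxo-4-[(phenylsulfanyl)methyl]oxolan-3-yl]hexyl 2-methylpropanoate
Conditions: CrCl2 (4 equiv), NiCl2 (2 mol %), DMF, rt
Reagents that add atoms: none
Why: Nozaki–Hiyama–Kishi coupling (oxidative addition of the triflate to zerovalent nickel, transmetallation to trivalent chromium, carbonyl addition) joins the two fragments chemoselectively at the aldehyde, and Felkin–Anh attack anti to the ring C–C bond that leads to the oxygen-bearing carbon sets the carbinol as S (modest selectivity expected, epimer separable).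

Step 13
Reactants: 21 (4S,6S)-6-hydroxy-4-methyl-5-methylidene-6-[(2R,3S,4R)-2-(2-methylprop-2-en-1-yl)-5-oxo-4-[(phenylsulfanyl)methyl]oxolan-3-yl]hexyl 2-methylpropanoate
Product: 22 (4S)-4-[(3R,3aS,4S,7aR)-4-hydroxy-6-methyl-2-oxo-3-[(phenylsulfanyl)methyl]-2,3,3a,4,7,7a-hexahydro-1-benzofuran-5-yl]pentyl 2-methylpropanoate
Conditions: second-generation Hoveyda–Grubbs catalyst (3 × 5 mol %), 2,6-dichloro-1,4-benzoquinone (20 mol %), toluene (5 mM), 100 °C
Reagents that add atoms: none
Why: Ring-closing metathesis of the two 1,1-disubstituted alkenes, helped by the free allylic hydroxyl and driven by loss of ethene, closes the cyclohexene ring with its tetrasubstituted double bond without touching any stereocentre.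

Step 14
Reactants: 22 (4S)-4-[(3R,3aS,4S,7aR)-4-hydroxy-6-methyl-2-oxo-3-[(phenylsulfanyl)methyl]-2,3,3a,4,7,7a-hexahydro-1-benzofuran-5-yl]pentyl 2-methylpropanoate; 2 2-methylpropanoyl chloride
Product: 23 (4S)-4-[(3R,3aR,4S,7aR)-6-methyl-4-[(2-methylpropanoyl)oxy]-2-oxo-3-[(phenylsulfanyl)methyl]-2,3,3a,4,7,7a-hexahydro-1-benzofuran-5-yl]pentyl 2-methylpropanoate
Conditions: 2 (2 equiv), pyridine, DMAP (cat.), CH2Cl2, 0 °C → rt
Reagents that add atoms: none
Why: DMAP-catalysed acylation of the hindered secondary allylic alcohol, with retention at carbon, installs the second isobutyrate.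

Step 15
Reactants: 23 (4S)-4-[(3R,3aR,4S,7aR)-6-methyl-4-[(2-methylpropanoyl)oxy]-2-oxo-3-[(phenylsulfanyl)methyl]-2,3,3a,4,7,7a-hexahydro-1-benzofuran-5-yl]pentyl 2-methylpropanoate
Product: 25 (4S)-4-[(3aR,4S,7aR)-6-methyl-3-methylidene-4-[(2-methylpropanoyl)oxy]-2-oxo-2,3,3a,4,7,7a-hexahydro-1-benzofuran-5-yl]pentyl 2-methylpropanoate, via sulfoxide 24 (not isolated)
Conditions: NaIO4 (1.1 equiv), MeOH/H2O, 0 °C → rt; extract; then toluene, CaCO3, 110 °C
Reagents that add atoms: none
Why: Chemoselective oxidation of the sulfide to the sulfoxide followed by thermal sulfoxide syn-elimination (the only β-hydrogen is the one α to the lactone carbonyl) unveils the α-methylene lactone and removes the temporary stereocentre.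

**Compound list**

1 | pent-4-en-1-ol | C=CCCCO | starting material
2 | 2-methylpropanoyl chloride | CC(C)C(=O)Cl | starting material
3 | pent-4-en-1-yl 2-methylpropanoate | C=CCCCOC(=O)C(C)C | intermediate
4 | (2E)-1,4-dibromobut-2-ene | BrC/C=C/CBr | starting material
5 | (4E)-6-bromohex-4-en-1-yl 2-methylpropanoate | BrC/C=C/CCCOC(=O)C(C)C | intermediate
6 | (4S)-4-methylhex-5-en-1-yl 2-methylpropanoate | C=C[C@@H](C)CCCOC(=O)C(C)C | intermediate
7 | (4S)-4-methyl-5-oxohexyl 2-methylpropanoate | CC(=O)[C@@H](C)CCCOC(=O)C(C)C | intermediate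
8 | potassium (3S)-3-methyl-6-[(2-methylpropanoyl)oxy]hex-1-en-2-olate | C=C([O-])[C@@H](C)CCCOC(=O)C(C)C.[K+] | intermediate (not isolated)
9 | (4S)-4-methyl-5-[(trifluoromethanesulfonyl)oxy]hex-5-en-1-yl 2-methylpropanoate | C=C(OS(=O)(=O)C(F)(F)F)[C@@H](C)CCCOC(=O)C(C)C | intermediate
10 | methyl prop-2-enoate | C=CC(=O)OC | starting material
11 | 2,2-dimethoxyacetaldehyde | COC(OC)C=O | starting material
12 | methyl 3-hydroxy-4,4-dimethoxy-2-methylidenebutanoate (racemic) | C=C(C(=O)OC)C(O)C(OC)OC | intermediate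
13 | methyl (2Z)-2-(bromomethyl)-4,4-dimethoxybut-2-enoate | BrC/C(C(=O)OC)=C\C(OC)OC | intermediate
14 | 3-methylbut-3-en-1-ol | C=C(C)CCO | starting material
15 | 3-methylbut-3-enal | C=C(C)CC=O | intermediate
16 | methyl (3R,4R)-3-(dimethoxymethyl)-6-methyl-2-methylidene-4-[(trimethylsilyl)oxy]hept-6-enoate | C=C(C(=O)OC)[C@@H](C(OC)OC)[C@H](O[Si](C)(C)C)CC(C)=C | intermediate (not isolated)
17 | methyl (3R,4R)-3-(dimethoxymethyl)-4-hydroxy-6-methyl-2-methylidenehept-6-enoate | C=C(C(=O)OC)[C@@H](C(OC)OC)[C@H](O)CC(C)=C | intermediate (not isolated)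
18 | (4R,5R)-4-(dimethoxymethyl)-3-methylidene-5-(2-methylprop-2-en-1-yl)oxolan-2-one | C=C1C(=O)O[C@H](CC(C)=C)[C@@H]1C(OC)OC | intermediate
19 | (3R,4R,5R)-4-(dimethoxymethyl)-5-(2-methylprop-2-en-1-yl)-3-[(phenylsulfanyl)methyl]oxolan-2-one | O=C1O[C@H](CC(C)=C)[C@H](C(OC)OC)[C@H]1CSc1ccccc1 | intermediate
20 | (2R,3R,4R)-2-(2-methylprop-2-en-1-yl)-5-oxo-4-[(phenylsulfanyl)methyl]oxolane-3-carbaldehyde | O=C1O[C@H](CC(C)=C)[C@H](C=O)[C@H]1CSc1ccccc1 | intermediate
21 | (4S,6S)-6-hydroxy-4-methyl-5-methylidene-6-[(2R,3S,4R)-2-(2-methylprop-2-en-1-yl)-5-oxo-4-[(phenylsulfanyl)methyl]oxolan-3-yl]hexyl 2-methylpropanoate | C=C([C@@H](C)CCCOC(=O)C(C)C)[C@@H](O)[C@H]1[C@@H](CC(C)=C)OC(=O)[C@@H]1CSc1ccccc1 | intermediate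
22 | (4S)-4-[(3R,3aS,4S,7aR)-4-hydroxy-6-methyl-2-oxo-3-[(phenylsulfanyl)methyl]-2,3,3a,4,7,7a-hexahydro-1-benzofuran-5-yl]pentyl 2-methylpropanoate | O=C1O[C@@H]2CC(C)=C([C@@H](C)CCCOC(=O)C(C)C)[C@@H](O)[C@@H]2[C@H]1CSc1ccccc1 | intermediate
23 | (4S)-4-[(3R,3aR,4S,7aR)-6-methyl-4-[(2-methylpropanoyl)oxy]-2-oxo-3-[(phenylsulfanyl)methyl]-2,3,3a,4,7,7a-hexahydro-1-benzofuran-5-yl]pentyl 2-methylpropanoate | O=C1O[C@@H]2CC(C)=C([C@@H](C)CCCOC(=O)C(C)C)[C@@H](OC(=O)C(C)C)[C@@H]2[C@H]1CSc1ccccc1 | intermediate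
24 | (4S)-4-[(3R,3aR,4S,7aR)-3-[(benzenesulfinyl)methyl]-6-methyl-4-[(2-methylpropanoyl)oxy]-2-oxo-2,3,3a,4,7,7a-hexahydro-1-benzofuran-5-yl]pentyl 2-methylpropanoate (both sulfur epimers) | O=C1O[C@@H]2CC(C)=C([C@@H](C)CCCOC(=O)C(C)C)[C@@H](OC(=O)C(C)C)[C@@H]2[C@H]1CS(=O)c1ccccc1 | intermediate (not isolated)
25 | (4S)-4-[(3aR,4S,7aR)-6-methyl-3-methylidene-4-[(2-methylpropanoyl)oxy]-2-oxo-2,3,3a,4,7,7a-hexahydro-1-benzofuran-5-yl]pentyl 2-methylpropanoate | C=C1C(=O)O[C@@H]2CC(C)=C([C@@H](C)CCCOC(=O)C(C)C)[C@@H](OC(=O)C(C)C)[C@H]12 | target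

**Step count**

Total step count: 15.
Longest linear sequence: 9 steps (steps 1–5 and 12–15; the line through steps 6, 7, 9–15 is also 9).

**Steps most likely to fail, with fallbacks**

Step 9 is the asymmetric chromium allylation. The enantioselectivity with this acetal-bearing bromide is unproven, aldehyde 15 can conjugate to the enal, and the allylmetal can lose methoxide. The fallback replaces the redox-generated allylchromium by a preformed allylboronate and a closed-transition-state allylboration; it sets out from 12 and 15 and comes back to the route at 18. Acetylation of 12 (Ac2O, DMAP) gives methyl 3-(acetyloxy)-4,4-dimethoxy-2-methylidenebutanoate F1. Copper-catalysed SN2′ borylation (CuCl, KOtBu, B2pin2, THF) gives methyl (2E)-4,4-dimethoxy-2-[(4,4,5,5-tetramethyl-1,3,2-dioxaborolan-2-yl)methyl]but-2-enoate F2, in which the acetal is cis to CH2B. Allylboration of 15 catalysed by a chiral phosphoric acid (TRIP, toluene, −30 °C) runs through a Zimmerman–Traxler chair and gives the syn borate ester methyl (3R,4R)-3-(dimethoxymethyl)-6-methyl-2-methylidene-4-[(4,4,5,5-tetramethyl-1,3,2-dioxaborolan-2-yl)oxy]hept-6-enoate F3. Hydrolysis gives 17, and PPTS in MeOH closes it to 18.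

Step 12 is the fragment coupling. The Felkin preference may be small or reversed, and aldehyde 20 is a β-acyloxy aldehyde with a cis-disposed methallyl group (risk of epimerisation, elimination or carbonyl-ene closure). The fallback sets the carbinol configuration by inversion instead of by facial selectivity; it sets out from 9 and 20 and comes back at 23. If the coupling gives mainly (4S,6R)-6-hydroxy-4-methyl-5-methylidene-6-[(2R,3S,4R)-2-(2-methylprop-2-en-1-yl)-5-oxo-4-[(phenylsulfanyl)methyl]oxolan-3-yl]hexyl 2-methylpropanoate F4, this epimer is cyclised under the step 13 conditions to (4S)-4-[(3R,3aS,4R,7aR)-4-hydroxy-6-methyl-2-oxo-3-[(phenylsulfanyl)methyl]-2,3,3a,4,7,7a-hexahydro-1-benzofuran-5-yl]pentyl 2-methylpropanoate F5. Mitsunobu esterification of F5 with 2-methylpropanoic acid (PPh3, DIAD, toluene, 0 °C → rt) then installs the isobutyrate with inversion and gives 23 directly.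

Step 13 is the most likely to fail. The ruthenium alkylidene has to engage a 1,1-disubstituted alkene flanked by two branched carbons to make a tetrasubstituted olefin, and the sulfide may slow the catalyst. The fallback is a relay ring-closing metathesis; it sets out from 7 (through its enolate 8) and comes back at 22. Alkylation of 8 with 5-iodopent-1-ene (THF/DMPU, −78 → −30 °C) gives (4S)-4-methyl-5-oxoundec-10-en-1-yl 2-methylpropanoate F6. Kinetic triflation on the methylene side (KN(SiMe3)2, PhNTf2) gives (4S)-4-methyl-5-[(trifluoromethanesulfonyl)oxy]undeca-5,10-dien-1-yl 2-methylpropanoate F7 as a 5E/5Z mixture, both isomers being usable. Nozaki–Hiyama–Kishi coupling of F7 with 20 (CrCl2, NiCl2 cat., DMF) gives (4S)-5-{(S)-hydroxy[(2R,3S,4R)-2-(2-methylprop-2-en-1-yl)-5-oxo-4-[(phenylsulfanyl)methyl]oxolan-3-yl]methyl}-4-methylundeca-5,10-dien-1-yl 2-methylpropanoate F8. With second-generation Grubbs catalyst (CH2Cl2, 40 °C) the metal loads on the unhindered terminal vinyl group, expels cyclopentene and is thereby placed as the alkylidene on the hindered carbon, which closes onto the methallyl group to give 22.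

**Further compounds**

F1 | step 9 | methyl 3-(acetyloxy)-4,4-dimethoxy-2-methylidenebutanoate (racemic) | C=C(C(=O)OC)C(OC(C)=O)C(OC)OC
F2 | step 9 | methyl (2E)-4,4-dimethoxy-2-[(4,4,5,5-tetramethyl-1,3,2-dioxaborolan-2-yl)methyl]but-2-enoate | COC(=O)/C(CB1OC(C)(C)C(C)(C)O1)=C/C(OC)OC
F3 | step 9 | methyl (3R,4R)-3-(dimethoxymethyl)-6-methyl-2-methylidene-4-[(4,4,5,5-tetramethyl-1,3,2-dioxaborolan-2-yl)oxy]hept-6-enoate | C=C(C(=O)OC)[C@@H](C(OC)OC)[C@H](OB1OC(C)(C)C(C)(C)O1)CC(C)=C
F4 | step 12 | (4S,6R)-6-hydroxy-4-methyl-5-methylidene-6-[(2R,3S,4R)-2-(2-methylprop-2-en-1-yl)-5-oxo-4-[(phenylsulfanyl)methyl]oxolan-3-yl]hexyl 2-methylpropanoate | C=C([C@@H](C)CCCOC(=O)C(C)C)[C@H](O)[C@H]1[C@@H](CC(C)=C)OC(=O)[C@@H]1CSc1ccccc1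
F5 | step 12 | (4S)-4-[(3R,3aS,4R,7aR)-4-hydroxy-6-methyl-2-oxo-3-[(phenylsulfanyl)methyl]-2,3,3a,4,7,7a-hexahydro-1-benzofuran-5-yl]pentyl 2-methylpropanoate | O=C1O[C@@H]2CC(C)=C([C@@H](C)CCCOC(=O)C(C)C)[C@H](O)[C@@H]2[C@H]1CSc1ccccc1
F6 | step 13 | (4S)-4-methyl-5-oxoundec-10-en-1-yl 2-methylpropanoate | C=CCCCCC(=O)[C@@H](C)CCCOC(=O)C(C)C
F7 | step 13 | (4S)-4-methyl-5-[(trifluoromethanesulfonyl)oxy]undeca-5,10-dien-1-yl 2-methylpropanoate (5E/5Z mixture) | C=CCCCC=C(OS(=O)(=O)C(F)(F)F)[C@@H](C)CCCOC(=O)C(C)C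
F8 | step 13 | (4S)-5-{(S)-hydroxy[(2R,3S,4R)-2-(2-methylprop-2-en-1-yl)-5-oxo-4-[(phenylsulfanyl)methyl]oxolan-3-yl]methyl}-4-methylundeca-5,10-dien-1-yl 2-methylpropanoate (5E/5Z mixture) | C=CCCCC=C([C@@H](C)CCCOC(=O)C(C)C)[C@@H](O)[C@H]1[C@@H](CC(C)=C)OC(=O)[C@@H]1CSc1ccccc1
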